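## Retrosynthetic overview

1. The last disconnection is C5–C6 of the acid chain (numbered from the amide C=O), the bond from the alkene CH to the CH2 next to the C7 methoxy carbon. It is made by nickel-electrocatalytic decarboxylative alkenylation of the N-hydroxyphthalimide ester of (3R,5S)-3-methoxy-5-methyldodecanoic acid with the unprotected (E)-5-iodopent-4-enamide that already carries the whole head group.
2. Enabling feature: C6 is a primary CH2 flanked only by the C7(OMe) stereocentre. C6–C7 is therefore the C2–C3 unit of a β-methoxy acid, and C6 can be generated as a radical that neither expels the β-methoxy group nor touches C7. C4=C5 is an isolated E-disubstituted alkene two CH2 groups from the amide, so C5 can be a geometrically pure alkenyl iodide. The ring A enone is branched at C2' and flanked by the C4' methyl group, so it stays out of the radical and cathodic events.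
3. Iodide half: the amide bond (N–C1) is formed after the C2'–Cb bond, which comes from Nozaki–Hiyama–Kishi coupling of the ring A 2-iodoenone with N-Boc-O-methyl-D-serinal. Ca = CH(N) comes from D-serine, and Cb = CH(OH) is set by Felkin–Anh control.
4. Ring A is the only ring (C1' C=O, C2' side-chain carbon, C3' =CH, C4' CHMe, C5' CHOH, C6' CMe2). It is closed first, by ring-closing metathesis at C2'=C3' of a dienone whose C4'/C5' pair comes from a Brown (Z)-crotylboration.
5. Ester half: C9 is set by copper-catalysed asymmetric conjugate addition and C7 by Noyori hydrogenation of a β-keto ester, followed by O-methylation and activation.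

Key step: step 21

Assumption: in step 15 the named ligand enantiomer is taken to give the (S) ester; both ligand enantiomers are sold, so the other one would be used should the sense be the opposite.

## Route

Step 1
Reactants: 1 methyl 3-hydroxy-2,2-dimethylpropanoate
Product: 2 3-hydroxy-N-methoxy-N,2,2-trimethylpropanamide
Conditions: MeNH(OMe)·HCl (1.6 equiv), i-PrMgCl (4.5 equiv), THF, −20 °C to rt
Reagents that add atoms: N,O-dimethylhydroxylamine hydrochloride, CNOC.Cl
Why: Weinreb amide formation by aminolysis of the ester with the chloromagnesium amide made in the flask, the free hydroxyl being only deprotonated and returned on work-up.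

Step 2
Reactants: 2 3-hydroxy-N-methoxy-N,2,2-trimethylpropanamide
Product: 3 N-methoxy-N,2,2-trimethyl-3-oxopropanamide
Conditions: Dess–Martin periodinane, CH2Cl2, 0 °C to rt
Reagents that add atoms: none
Why: Dess–Martin oxidation of a primary neopentyl alcohol, which stops at the non-enolisable aldehyde and leaves the Weinreb amide alone.

Step 3
Reactants: 3 N-methoxy-N,2,2-trimethyl-3-oxopropanamide; 4 cis-2-butene
Product: 6 (3R,4S)-3-hydroxy-N-methoxy-N,2,2,4-tetramethylhex-5-enamide, via borinate adduct 5 (not isolated)
Conditions: 4 (excess), n-BuLi, KOt-Bu, THF, −78 to −45 °C; (+)-Ipc2BOMe, −78 °C; BF3·OEt2; then 3, −78 °C; then NaOH, H2O2, 0 °C to rt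
Reagents that add atoms: (+)-B-methoxydiisopinocampheylborane, made from (−)-α-pinene (its boron and Ipc groups stand only in 5), COB([C@H]1C[C@H]2C[C@@H]([C@@H]1C)C2(C)C)[C@H]1C[C@H]2C[C@@H]([C@@H]1C)C2(C)C
Why: Brown asymmetric crotylboration through a closed chair (Zimmerman–Traxler) transition state: the Z geometry of the crotyl group sets the syn C3/C4 relation (trans on ring A later), and the isopinocampheyl groups derived from (−)-α-pinene choose the aldehyde face that gives the (3R) carbinol, the same sense as with other α-quaternary aldehydes.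

Step 4
Reactants: 6 (3R,4S)-3-hydroxy-N-methoxy-N,2,2,4-tetramethylhex-5-enamide
Product: 7 (3R,4S)-N-methoxy-N,2,2,4-tetramethyl-3-(triethylsilyloxy)hex-5-enamide
Conditions: TESOTf, 2,6-lutidine, CH2Cl2, −78 to 0 °C
Reagents that add atoms: triethylsilyl triflate, CC[Si](CC)(CC)OS(=O)(=O)C(F)(F)F
Why: Silyl ether formation with the reactive triflate copes with the hindered carbinol, and triethylsilyl is chosen because it survives steps 5 to 10 yet falls together with Boc in step 11.

Step 5
Reactants: 7 (3R,4S)-N-methoxy-N,2,2,4-tetramethyl-3-(triethylsilyloxy)hex-5-enamide; 8 vinylmagnesium bromide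
Product: 9 (5R,6S)-4,4,6-trimethyl-5-(triethylsilyloxy)octa-1,7-dien-3-one
Conditions: CH2=CHMgBr (3 equiv), THF, 0 °C to rt; inverse quench into cold aq NaHSO4
Reagents that add atoms: none
Why: Weinreb ketone synthesis: the chelated tetrahedral adduct prevents a second addition, and the inverse acidic quench protonates the released MeNH(OMe) before it can add to the vinyl ketone.

Step 6
Reactants: 9 (5R,6S)-4,4,6-trimethyl-5-(triethylsilyloxy)octa-1,7-dien-3-one
Product: 10 (4S,5R)-4,6,6-trimethyl-5-(triethylsilyloxy)cyclohex-2-en-1-one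
Conditions: second-generation Grubbs catalyst (5 mol%), CH2Cl2 (0.005 M), reflux
Reagents that add atoms: none
Why: Ring-closing metathesis of a vinyl ketone with a monosubstituted alkene closes six-membered ring A at C2'=C3' with loss of ethene, a well-known entry to cyclohexenones that does not touch C4' and C5'.

Step 7
Reactants: 10 (4S,5R)-4,6,6-trimethyl-5-(triethylsilyloxy)cyclohex-2-en-1-one
Product: 11 (4S,5R)-2-iodo-4,6,6-trimethyl-5-(triethylsilyloxy)cyclohex-2-en-1-one
Conditions: I2, pyridine/CH2Cl2 1:1, 0 °C to rt
Reagents that add atoms: iodine, [I][I]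
Why: Johnson α-iodination (conjugate addition of pyridine, iodination of the enolate, loss of pyridine) places iodine at C2', the only enone α-position, since C6' is quaternary.

Step 8
Reactants: 12 N-Boc-O-methyl-D-serine, (R)-2-(tert-butoxycarbonylamino)-3-methoxypropanoic acid
Product: 13 tert-butyl (R)-[1-methoxy-3-[methoxy(methyl)amino]-3-oxopropan-2-yl]carbamate
Conditions: MeNH(OMe)·HCl, EDC·HCl, N-methylmorpholine, CH2Cl2, −15 °C to rt
Reagents that add atoms: N,O-dimethylhydroxylamine hydrochloride, CNOC.Cl
Why: Carbodiimide coupling to the Weinreb amide, in which the urethane N-protecting group guards Ca against racemisation.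

Step 9
Reactants: 13 tert-butyl (R)-[1-methoxy-3-[methoxy(methyl)amino]-3-oxopropan-2-yl]carbamate
Product: 14 N-Boc-O-methyl-D-serinal, tert-butyl (R)-(1-methoxy-3-oxopropan-2-yl)carbamate
Conditions: LiAlH4, THF, 0 °C; aq KHSO4; used crude
Reagents that add atoms: none
Why: Hydride reduction of a Weinreb amide stops at the chelated hemiaminal and gives the aldehyde on work-up, which is used at once and unpurified so that Ca does not epimerise and methanol is not eliminated.

Step 10
Reactants: 11 (4S,5R)-2-iodo-4,6,6-trimethyl-5-(triethylsilyloxy)cyclohex-2-en-1-one; 14 N-Boc-O-methyl-D-serinal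
Product: 16 tert-butyl N-[(1S,2R)-1-hydroxy-3-methoxy-1-[(3S,4R)-3,5,5-trimethyl-6-oxo-4-(triethylsilyloxy)cyclohex-1-en-1-yl]propan-2-yl]carbamate, via alkenylchromium dichloride 15 (not isolated)
Conditions: CrCl2 (4 equiv), NiCl2 (2 mol%), DMSO, rt
Reagents that add atoms: CrCl2 (chromium and chlorine stand only in 15), Cl[Cr]Cl
Why: Nozaki–Hiyama–Kishi reaction: zerovalent nickel inserts into the C–I bond and transmetalation gives alkenylchromium species 15, which tolerates its own hindered ketone and adds only to the aldehyde; in the strongly donating solvent chelation by the carbamate is suppressed, so Felkin–Anh attack anti to the NHBoc group should give the anti amino alcohol, that is (S) at Cb.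

Step 11
Reactants: 16 the Boc/TES-protected carbinol of step 10
Product: 17 (4S,5R)-2-[(1S,2R)-2-amino-1-hydroxy-3-methoxypropyl]-5-hydroxy-4,6,6-trimethylcyclohex-2-en-1-one hydrochloride
Conditions: HCl (3 M in MeOH), 0 °C to rt
Reagents that add atoms: hydrogen chloride, Cl
Why: Acidolysis removes the Boc group and methanolysis the triethylsilyl ether in one operation, while Cb–OH does not ionise because the cation would sit next to the electron-poor enone, and the amine is kept as its salt so that it cannot add to the enone.

Step 12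
Reactants: 18 pent-4-yn-1-ol
Product: 20 (E)-5-iodopent-4-en-1-ol, via alkenylzirconocene chloride 19 (not isolated)
Conditions: Cp2ZrHCl (2.2 equiv), THF, rt; then I2, 0 °C
Reagents that add atoms: iodine, [I][I]; Cp2ZrHCl (zirconium stands only in 19), [H][Zr](Cl)(C1C=CC=C1)C1C=CC=C1
Why: Hydrozirconation of the terminal alkyne is a syn, anti-Markovnikov addition (the first equivalent of Cp2ZrHCl is spent on the hydroxyl group), and iodinolysis of the C–Zr bond goes with retention, so that only the E-iodide should form.

Step 13
Reactants: 20 (E)-5-iodopent-4-en-1-ol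
Product: 21 (E)-5-iodopent-4-enoic acid
Conditions: TEMPO (20 mol%), PhI(OAc)2 (2.2 equiv), MeCN/H2O 1:1, rt
Reagents that add atoms: water, O
Why: Oxoammonium (TEMPO) oxidation of the primary alcohol through the aldehyde hydrate to the acid, mild enough for the alkenyl iodide.

Step 14
Reactants: 17 the amino diol hydrochloride of step 11; 21 (E)-5-iodopent-4-enoic acid
Product: 22 (E)-N-[(1S,2R)-1-hydroxy-1-[(3S,4R)-4-hydroxy-3,5,5-trimethyl-6-oxocyclohex-1-en-1-yl]-3-methoxypropan-2-yl]-5-iodopent-4-enamide
Conditions: EDC·HCl, HOBt, i-Pr2NEt, CH2Cl2/DMF, 0 °C to rt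
Reagents that add atoms: none
Why: Carbodiimide/HOBt amide coupling, in which the primary amine set free by the base is acylated far faster than the two hindered secondary hydroxyl groups.

Step 15
Reactants: 23 methyl (E)-but-2-enoate (methyl crotonate); 24 n-heptylmagnesium bromide
Product: 25 methyl (S)-3-methyldecanoate
Conditions: CuBr·SMe2 (1 mol%), (R)-1-[(Sp)-2-(diphenylphosphino)ferrocenyl]ethyldicyclohexylphosphine (1.2 mol%), t-BuOMe, −75 °C; then MeOH, aq NH4Cl
Reagents that add atoms: none
Why: Copper-catalysed enantioselective conjugate addition of a Grignard reagent to an α,β-unsaturated ester, in which the ferrocenyl diphosphine on copper decides the face of the crotonate and so sets the methyl-bearing centre (later C9) as (S).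

Step 16
Reactants: 25 methyl (S)-3-methyldecanoate; 26 tert-butyl acetate
Product: 27 tert-butyl (S)-5-methyl-3-oxododecanoate
Conditions: 26 (3.5 equiv), LiN(i-Pr)2 (3.5 equiv), THF, −78 °C; then 25, −78 to 0 °C
Reagents that add atoms: none
Why: Crossed Claisen condensation, made clean by an excess of the lithium enolate of 26, which self-condenses only slowly at low temperature and also deprotonates the β-keto ester as it forms.

Step 17
Reactants: 27 tert-butyl (S)-5-methyl-3-oxododecanoate
Product: 28 tert-butyl (3R,5S)-3-hydroxy-5-methyldodecanoate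
Conditions: RuCl2[(R)-BINAP] (0.5 mol%), H2 (10 bar), MeOH, 50 °C
Reagents that add atoms: none
Why: Noyori asymmetric hydrogenation of a β-keto ester: the (R)-BINAP ruthenium catalyst delivers hydrogen under catalyst control to give the (3R) alcohol (later C7), whatever the remote C5 methyl centre prefers.

Step 18
Reactants: 28 tert-butyl (3R,5S)-3-hydroxy-5-methyldodecanoate
Product: 29 tert-butyl (3R,5S)-3-methoxy-5-methyldodecanoate
Conditions: Me3OBF4, 1,8-bis(dimethylamino)naphthalene, 4 Å MS, CH2Cl2, 0 °C to rt
Reagents that add atoms: trimethyloxonium tetrafluoroborate, C[O+](C)C.F[B-](F)(F)F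
Why: O-methylation with Meerwein salt and a non-nucleophilic proton scavenger avoids alkoxide formation and therefore retro-aldol cleavage or β-elimination of the β-hydroxy ester.

Step 19
Reactants: 29 tert-butyl (3R,5S)-3-methoxy-5-methyldodecanoate
Product: 30 (3R,5S)-3-methoxy-5-methyldodecanoic acid
Conditions: CF3CO2H/CH2Cl2 1:4, 0 °C to rt
Reagents that add atoms: none
Why: Acidolysis of the tert-butyl ester frees the acid without the base that could eliminate the β-methoxy group.

Step 20
Reactants: 30 (3R,5S)-3-methoxy-5-methyldodecanoic acid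
Product: 31 1,3-dioxoisoindolin-2-yl (3R,5S)-3-methoxy-5-methyldodecanoate
Conditions: N-hydroxyphthalimide, DIC, DMAP (10 mol%), CH2Cl2, rt
Reagents that add atoms: N-hydroxyphthalimide, O=C1c2ccccc2C(=O)N1O
Why: Steglich-type carbodiimide esterification gives the redox-active N-hydroxyphthalimide ester, which can be isolated by a short filtration over silica.

Step 21
Reactants: 22 the (E)-5-iodopent-4-enamide of step 14; 31 1,3-dioxoisoindolin-2-yl (3R,5S)-3-methoxy-5-methyldodecanoate
Product: 33 (4E,7R,9S)-N-[(1S,2R)-1-hydroxy-1-[(3S,4R)-4-hydroxy-3,5,5-trimethyl-6-oxocyclohex-1-en-1-yl]-3-methoxypropan-2-yl]-7-methoxy-9-methylhexadec-4-enamide, via primary alkyl radical 32 (not isolated)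
Conditions: 31 (1.5 equiv), NiCl2·6H2O (20 mol%), 2,2'-bipyridine (20 mol%), AgNO3 (0.3 equiv), LiCl, DMF, Mg anode, reticulated vitreous carbon cathode, undivided cell, constant current, rt
Reagents that add atoms: none
Why: Mechanism: the cathode reduces divalent nickel/bipyridine to low-valent nickel, which inserts into the C5–I bond of 22 with retention, while one-electron reduction of 31 (by low-valent nickel or at the silver-coated cathode) expels phthalimide anion and CO2 and leaves the primary C6 radical 32; capture of 32 by the alkenylnickel species and reductive elimination from trivalent nickel forge C5–C6, and the Mg anode supplies the electrons. The closest known reaction type is the nickel-electrocatalytic decarboxylative alkenylation of N-hydroxyphthalimide esters with alkenyl iodides, which is established for primary esters and E-1,2-disubstituted iodides. No ring is closed and no stereocentre is created: the E geometry of C4=C5 is inherited from 22 because both organometallic steps are stereoretentive, C7 sits one atom away from the radical centre and is not touched, and the other five stereocentres are spectators. The selectivity needed is chemoselectivity for the C–I bond and the activated ester over the ring A enone: 31 and the catalyst are reduced at clearly less negative potential than an enone, so constant current with 31 in excess keeps the cathode away from it, and radical addition to C3' is slowed by the C4' methyl group and the branched C2' substituent while capture by nickel is fast. The radical polarity is what the C7 methoxy group demands, since a C6 organozinc or organomagnesium reagent would lose methoxide by β-elimination whereas a β-methoxyalkyl radical does not fragment, and the neutral medium leaves both hydroxyl groups and the amide N–H alone. One operation thus joins the two halves without any protecting group and gives the target itself.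

## Compound list

1 | methyl 3-hydroxy-2,2-dimethylpropanoate | COC(=O)C(C)(C)CO | starting material
2 | 3-hydroxy-N-methoxy-N,2,2-trimethylpropanamide | CON(C)C(=O)C(C)(C)CO | intermediate
3 | N-methoxy-N,2,2-trimethyl-3-oxopropanamide | CON(C)C(=O)C(C)(C)C=O | intermediate
4 | cis-2-butene | C/C=C\C | starting material
5 | diisopinocampheylborinate of 6 (borinate adduct, not isolated) | C=C[C@H](C)[C@@H](OB([C@H]1C[C@H]2C[C@@H]([C@@H]1C)C2(C)C)[C@H]1C[C@H]2C[C@@H]([C@@H]1C)C2(C)C)C(C)(C)C(=O)N(C)OC | intermediate
6 | (3R,4S)-3-hydroxy-N-methoxy-N,2,2,4-tetramethylhex-5-enamide | C=C[C@H](C)[C@@H](O)C(C)(C)C(=O)N(C)OC | intermediate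
7 | (3R,4S)-N-methoxy-N,2,2,4-tetramethyl-3-(triethylsilyloxy)hex-5-enamide | C=C[C@H](C)[C@@H](O[Si](CC)(CC)CC)C(C)(C)C(=O)N(C)OC | intermediate
8 | vinylmagnesium bromide | C=C[Mg]Br | starting material
9 | (5R,6S)-4,4,6-trimethyl-5-(triethylsilyloxy)octa-1,7-dien-3-one | C=C[C@H](C)[C@@H](O[Si](CC)(CC)CC)C(C)(C)C(=O)C=C | intermediate
10 | (4S,5R)-4,6,6-trimethyl-5-(triethylsilyloxy)cyclohex-2-en-1-one | O=C1C=C[C@H](C)[C@@H](O[Si](CC)(CC)CC)C1(C)C | intermediate
11 | (4S,5R)-2-iodo-4,6,6-trimethyl-5-(triethylsilyloxy)cyclohex-2-en-1-one | O=C1C(I)=C[C@H](C)[C@@H](O[Si](CC)(CC)CC)C1(C)C | intermediate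
12 | N-Boc-O-methyl-D-serine | CC(C)(C)OC(=O)N[C@H](COC)C(=O)O | starting material
13 | tert-butyl (R)-[1-methoxy-3-[methoxy(methyl)amino]-3-oxopropan-2-yl]carbamate | CC(C)(C)OC(=O)N[C@H](COC)C(=O)N(C)OC | intermediate
14 | N-Boc-O-methyl-D-serinal, tert-butyl (R)-(1-methoxy-3-oxopropan-2-yl)carbamate | CC(C)(C)OC(=O)N[C@H](COC)C=O | intermediate
15 | alkenylchromium dichloride derived from 11 (not isolated) | O=C1C([Cr](Cl)Cl)=C[C@H](C)[C@@H](O[Si](CC)(CC)CC)C1(C)C | intermediate
16 | tert-butyl N-[(1S,2R)-1-hydroxy-3-methoxy-1-[(3S,4R)-3,5,5-trimethyl-6-oxo-4-(triethylsilyloxy)cyclohex-1-en-1-yl]propan-2-yl]carbamate | CC(C)(C)OC(=O)N[C@H](COC)[C@@H](O)C1=C[C@H](C)[C@@H](O[Si](CC)(CC)CC)C(C)(C)C1=O | intermediate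
17 | (4S,5R)-2-[(1S,2R)-2-amino-1-hydroxy-3-methoxypropyl]-5-hydroxy-4,6,6-trimethylcyclohex-2-en-1-one hydrochloride | Cl.N[C@H](COC)[C@@H](O)C1=C[C@H](C)[C@@H](O)C(C)(C)C1=O | intermediate
18 | pent-4-yn-1-ol | C#CCCCO | starting material
19 | (E)-alkenylzirconocene chloride, zirconium alkoxide at oxygen (not isolated) | Cl[Zr](/C=C/CCCO[Zr](Cl)(C1C=CC=C1)C1C=CC=C1)(C1C=CC=C1)C1C=CC=C1 | intermediate
20 | (E)-5-iodopent-4-en-1-ol | OCCC/C=C/I | intermediate
21 | (E)-5-iodopent-4-enoic acid | OC(=O)CC/C=C/I | intermediate
22 | (E)-N-[(1S,2R)-1-hydroxy-1-[(3S,4R)-4-hydroxy-3,5,5-trimethyl-6-oxocyclohex-1-en-1-yl]-3-methoxypropan-2-yl]-5-iodopent-4-enamide | I/C=C/CCC(=O)N[C@H](COC)[C@@H](O)C1=C[C@H](C)[C@@H](O)C(C)(C)C1=O | intermediate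
23 | methyl (E)-but-2-enoate | C/C=C/C(=O)OC | starting material
24 | n-heptylmagnesium bromide | CCCCCCC[Mg]Br | starting material
25 | methyl (S)-3-methyldecanoate | CCCCCCC[C@H](C)CC(=O)OC | intermediate
26 | tert-butyl acetate | CC(=O)OC(C)(C)C | starting material
27 | tert-butyl (S)-5-methyl-3-oxododecanoate | CCCCCCC[C@H](C)CC(=O)CC(=O)OC(C)(C)C | intermediate
28 | tert-butyl (3R,5S)-3-hydroxy-5-methyldodecanoate | CCCCCCC[C@H](C)C[C@H](CC(=O)OC(C)(C)C)O | intermediate
29 | tert-butyl (3R,5S)-3-methoxy-5-methyldodecanoate | CCCCCCC[C@H](C)C[C@H](CC(=O)OC(C)(C)C)OC | intermediate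
30 | (3R,5S)-3-methoxy-5-methyldodecanoic acid | CCCCCCC[C@H](C)C[C@H](CC(=O)O)OC | intermediate
31 | 1,3-dioxoisoindolin-2-yl (3R,5S)-3-methoxy-5-methyldodecanoate | CCCCCCC[C@H](C)C[C@H](CC(=O)ON1C(=O)c2ccccc2C1=O)OC | intermediate
32 | 2-methoxy-4-methylundecyl radical, configuration as in 31 (not isolated) | CCCCCCC[C@H](C)C[C@H]([CH2])OC | intermediate
33 | (4E,7R,9S)-N-[(1S,2R)-1-hydroxy-1-[(3S,4R)-4-hydroxy-3,5,5-trimethyl-6-oxocyclohex-1-en-1-yl]-3-methoxypropan-2-yl]-7-methoxy-9-methylhexadec-4-enamide | CCCCCCC[C@H](C)C[C@H](C/C=C/CCC(=O)N[C@H](COC)[C@@H](O)C1=C[C@H](C)[C@@H](O)C(C)(C)C1=O)OC | target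

## Step count

Total step count: 21.
Longest linear sequence: 11 steps (steps 1–7, 10, 11, 14, 21).

## Steps most likely to fail

**Step 21.** The ring A enone may be reduced at the cathode or by low-valent nickel, or it may intercept the C6 radical. The polar head group may also bind nickel. In any of these cases, loss of iodine from 22 and self-coupling of the radical would outrun the cross-coupling.

The fallback sets out from 21 and 31 and comes back to the route at 33. It forms the same C5–C6 bond before the head group is attached, on a partner that has no enone, hydroxyl or N–H.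
- Acid 21 is esterified (Boc2O, DMAP, t-BuOH) to tert-butyl (E)-5-iodopent-4-enoate F1.
- The same nickel-electrocatalytic decarboxylative alkenylation with 31 gives tert-butyl (4E,7R,9S)-7-methoxy-9-methylhexadec-4-enoate F2.
- CF3CO2H in CH2Cl2 frees (4E,7R,9S)-7-methoxy-9-methylhexadec-4-enoic acid F3.
- EDC·HCl/HOBt/i-Pr2NEt coupling of this acid with amine salt 17 gives 33.

**Step 10.** The facial bias of an aldehyde that carries an N–H carbamate may be weak, because chelation competes with the Felkin–Anh mode. The aldehyde may also epimerise or lose methanol before it is attacked.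

The fallback sets out from 11 and comes back to the route at 22. It uses an aldehyde whose nitrogen is locked in a ring.
- Iodoenone 11 is coupled under the same chromium/nickel conditions with the purchased (R)-Garner aldehyde F4. This is the standard partner for anti-selective alkenyl additions, and it gives the oxazolidine carbinol F5.
- HCl in aqueous MeOH strips acetonide, Boc and triethylsilyl groups to give the amino triol hydrochloride F6.
- Acylation with 21 (EDC·HCl, HOBt, i-Pr2NEt) gives the triol amide F7.
- Its only primary hydroxyl group is methylated selectively (Me3OBF4, 1 equiv, 1,8-bis(dimethylamino)naphthalene, CH2Cl2, 0 °C). The two secondary hydroxyl groups are both flanked by branched carbons. The product is 22.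

**Step 5.** Addition to the neopentyl Weinreb amide may be slow, so that base-induced loss of formaldehyde from the N-methoxy group, or addition of the released amine to the vinyl ketone, takes over.

The fallback sets out from 7 and comes back to the route at 9. It passes through the aldehyde oxidation level.
- i-Bu2AlH (CH2Cl2, −78 °C) reduces 7 to (3R,4S)-2,2,4-trimethyl-3-(triethylsilyloxy)hex-5-enal F8.
- CH2=CHMgBr adds to it to give (5R,6S)-4,4,6-trimethyl-5-(triethylsilyloxy)octa-1,7-dien-3-ol F9 as a mixture at the new carbinol, which does not matter.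
- Dess–Martin oxidation then gives 9.

Further compounds
F1 | step 21 | tert-butyl (E)-5-iodopent-4-enoate | CC(C)(C)OC(=O)CC/C=C/I
F2 | step 21 | tert-butyl (4E,7R,9S)-7-methoxy-9-methylhexadec-4-enoate | CCCCCCC[C@H](C)C[C@H](C/C=C/CCC(=O)OC(C)(C)C)OC
F3 | step 21 | (4E,7R,9S)-7-methoxy-9-methylhexadec-4-enoic acid | CCCCCCC[C@H](C)C[C@H](C/C=C/CCC(=O)O)OC
F4 | step 10 | (R)-Garner aldehyde, tert-butyl (R)-4-formyl-2,2-dimethyloxazolidine-3-carboxylate (purchased) | CC(C)(C)OC(=O)N1[C@H](COC1(C)C)C=O
F5 | step 10 | oxazolidine carbinol, tert-butyl (R)-4-[(S)-hydroxy[(3S,4R)-3,5,5-trimethyl-6-oxo-4-(triethylsilyloxy)cyclohex-1-en-1-yl]methyl]-2,2-dimethyloxazolidine-3-carboxylate | CC(C)(C)OC(=O)N1[C@H](COC1(C)C)[C@@H](O)C2=C[C@H](C)[C@@H](O[Si](CC)(CC)CC)C(C)(C)C2=O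
F6 | step 10 | amino triol hydrochloride, (4S,5R)-2-[(1S,2R)-2-amino-1,3-dihydroxypropyl]-5-hydroxy-4,6,6-trimethylcyclohex-2-en-1-one hydrochloride | Cl.N[C@H](CO)[C@@H](O)C1=C[C@H](C)[C@@H](O)C(C)(C)C1=O
F7 | step 10 | triol amide, (E)-N-[(1S,2R)-1,3-dihydroxy-1-[(3S,4R)-4-hydroxy-3,5,5-trimethyl-6-oxocyclohex-1-en-1-yl]propan-2-yl]-5-iodopent-4-enamide | I/C=C/CCC(=O)N[C@H](CO)[C@@H](O)C1=C[C@H](C)[C@@H](O)C(C)(C)C1=O
F8 | step 5 | (3R,4S)-2,2,4-trimethyl-3-(triethylsilyloxy)hex-5-enal | C=C[C@H](C)[C@@H](O[Si](CC)(CC)CC)C(C)(C)C=O
F9 | step 5 | (5R,6S)-4,4,6-trimethyl-5-(triethylsilyloxy)octa-1,7-dien-3-ol, both C3 epimers | C=C[C@H](C)[C@@H](O[Si](CC)(CC)CC)C(C)(C)C(O)C=C
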